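**Strategy.** The carbocycle of the 6-oxabicyclo[3.2.1]octane core is closed at C2–C3, the bond joining the tertiary carbinol carbon (C2, next to the quaternary C1) to the neighbouring ring CH2. A samarium diiodide ketyl–enone cyclisation of an open-chain methyl 2-acetyl-3-acryloylhexanoate, which already carries the irone-derived dienyl chain and the C8 stereocentre, forms this bond, the six-membered ring and the C2 stereocentre in one operation. It exploits the 1,2-relationship of the C2 hydroxyl to the C1 ester (samarium chelation) and its 1,4-relationship to the C5 carbonyl (homo-aldol polarity). The O6–C7 ether bridge is closed afterwards by oxa-Michael addition onto a C5 alkylidene propanal.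

Key step: step 11

Assumption: (+)-cis-α-irone (1), the (1R,5S) enantiomer of natural orris oil, and aldehyde 7 are taken as purchasable; all other inputs are catalogue reagents.

Locants and abbreviations: C1 (quaternary, bears the chain), C2 (carbinol), C3, C4, C5 (ether bridgehead), O6, C7 (OCH2), C8 (CH bearing the hydroxypropyl group) are the positions of the 6-oxabicyclo[3.2.1]octane of the target; Cα is the propanal CH. Ch = (3E,5E)-4-methyl-6-[(1R,5S)-2,5,6,6-tetramethylcyclohex-2-en-1-yl]hexa-3,5-dien-1-yl; TBS = tert-butyldimethylsilyl.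

## Route

Step 1
Reactants: 1 (+)-cis-α-irone, (3E)-4-[(1R,5S)-2,5,6,6-tetramethylcyclohex-2-en-1-yl]but-3-en-2-one
Product: 3 (3E)-4-[(1R,5S)-2,5,6,6-tetramethylcyclohex-2-en-1-yl]but-3-en-1-yne, via enol phosphate 2 (not isolated)
Conditions: LiN(iPr)2 (1.1 equiv), THF, −78 °C; ClP(O)(OEt)2, −78 °C → rt; then LiN(iPr)2 (2.3 equiv), −78 °C → rt; H2O
Reagents that add atoms: none
Why: The enol phosphate route from methyl ketones to terminal alkynes (kinetic methyl enolate, O-phosphorylation, base-induced elimination) is established for ionone-type dienones and should leave both ring stereocentres untouched.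

Step 2
Reactants: 3 enyne
Product: 5 Ch–OH, (3E,5E)-4-methyl-6-[(1R,5S)-2,5,6,6-tetramethylcyclohex-2-en-1-yl]hexa-3,5-dien-1-ol, via dienylalane 4 (not isolated)
Conditions: Me3Al (2 equiv), Cp2ZrCl2 (0.25 equiv), ClCH2CH2Cl, 0 °C → rt; then n-BuLi, THF, −78 °C; ethylene oxide, −78 → 0 °C; aq. Rochelle salt
Reagents that add atoms: trimethylaluminium C[Al](C)C; ethylene oxide C1CO1
Why: Zirconium-catalysed Negishi carboalumination adds methyl and aluminium syn across the terminal alkyne (methyl to the internal carbon), and the derived alanate should open ethylene oxide with retention, which fixes the (3E) trisubstituted alkene.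

Step 3
Reactants: 5 Ch–OH
Product: 6 Ch–I, (1R,5S)-1-[(1E,3E)-6-iodo-3-methylhexa-1,3-dien-1-yl]-2,5,6,6-tetramethylcyclohex-2-ene
Conditions: I2, PPh3, imidazole, CH2Cl2, 0 °C
Reagents that add atoms: iodine II
Why: Appel-type iodination converts the primary alcohol into the iodide by SN2 displacement under near-neutral conditions that should spare the diene.

Step 4
Reactants: 7 4-(tert-butyldimethylsilyloxy)butanal; 8 nitromethane
Product: 10 tert-butyldimethyl{[(4E)-5-nitropent-4-en-1-yl]oxy}silane, via nitro alcohol 9 (not isolated)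
Conditions: 8 (5 equiv), Et3N (0.2 equiv), THF, 0 °C → rt; evaporate; then MsCl, Et3N, CH2Cl2, −20 → 0 °C
Reagents that add atoms: none
Why: Henry reaction followed by mesylation and E1cB elimination should give the conjugated (E)-nitroalkene, the thermodynamically preferred isomer.

Step 5
Reactants: 10 nitroalkene; 11 dimethyl malonate
Product: 12 dimethyl 2-[(2S)-5-(TBSO)-1-nitropentan-2-yl]propanedioate
Conditions: 1-[3,5-bis(trifluoromethyl)phenyl]-3-[(1R,2R)-2-(dimethylamino)cyclohexyl]thiourea (10 mol %), toluene, rt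
Reagents that add atoms: none
Why: Bifunctional thiourea–amine catalysed Michael addition of a malonate to a nitroalkene: the catalyst holds the nitro group and the malonate enolate and delivers the nucleophile to one face, which sets the future C8 stereocentre (the (R,R) catalyst is chosen by analogy with the aryl series; its antipode serves if the facial sense proves opposite).

Step 6
Reactants: 12 nitro diester
Product: 13 dimethyl 2-[(2S)-5-(TBSO)-1-oxopentan-2-yl]propanedioate
Conditions: NaOMe (1.05 equiv), MeOH, 0 °C; then TiCl3 (4 equiv), NH4OAc, H2O/MeOH (pH 5–6), 0 °C → rt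
Reagents that add atoms: water O
Why: Reductive Nef reaction (nitronate reduced by trivalent titanium to the imine, then hydrolysed) should turn the primary nitro group into the aldehyde under buffered conditions that keep the α-stereocentre and the silyl ether.

Step 7
Reactants: 13 aldehyde
Product: 15 methyl (4S)-4-[3-(TBSO)propyl]-5-ethenyl-2-oxooxolane-3-carboxylate (epimers at C3 and C5), via hydroxy diester 14 (not isolated)
Conditions: CH2=CHMgBr (2.2 equiv), THF, −78 °C; AcOH; then pyridinium p-toluenesulfonate (cat.), CH2Cl2, rt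
Reagents that add atoms: vinylmagnesium bromide C=C[Mg]Br
Why: Grignard 1,2-addition to the aldehyde (the first equivalent parks the malonate as its magnesium enolate) followed by lactonisation of the γ-hydroxy diester; the carbinol configuration is irrelevant because that carbon is oxidised in step 10.

Step 8
Reactants: 15 lactone; 6 Ch–I
Product: 16 methyl (3S,4S)-4-[3-(TBSO)propyl]-3-Ch-5-ethenyl-2-oxooxolane-3-carboxylate (C5 epimers; Ch trans to the silyloxypropyl group)
Conditions: NaH (1.1 equiv), DMF, 0 °C; then 6, rt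
Reagents that add atoms: none
Why: SN2 C-alkylation of the stabilised α-carbomethoxy lactone enolate; the iodide should enter anti to the adjacent ring substituent, which sets the quaternary centre (future C1) with the chain trans to the silyloxypropyl group.

Step 9
Reactants: 16 quaternary lactone
Product: 17 methyl (2R,3S)-2-acetyl-2-Ch-3-(1-hydroxyprop-2-en-1-yl)-6-(TBSO)hexanoate (carbinol epimers, in equilibrium with the lactol)
Conditions: MeLi (1.1 equiv), THF, −78 °C; aq. NH4Cl at −78 °C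
Reagents that add atoms: methyllithium [Li]C
Why: Organolithium mono-addition to a γ-lactone (stable lithium lactolate at −78 °C) should be faster than attack on the neopentyl-type methyl ester, so the ring carbonyl becomes the methyl ketone and the allylic alcohol is released.

Step 10
Reactants: 17 hydroxy ketone
Product: 18 methyl (2R,3S)-2-acetyl-2-Ch-3-(prop-2-enoyl)-6-(TBSO)hexanoate
Conditions: Dess–Martin periodinane, NaHCO3, CH2Cl2, 0 °C → rt
Reagents that add atoms: none
Why: Dess–Martin oxidation of the secondary allylic alcohol (through the open hydroxy ketone) gives the vinyl ketone under non-basic conditions that should not epimerise the adjacent stereocentre.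

Step 11
Reactants: 18 keto enone
Product: 20 methyl (1R,2S,6S)-2-hydroxy-2-methyl-5-oxo-6-[3-(TBSO)propyl]-1-Ch-cyclohexane-1-carboxylate, via samarium enolate 19 (not isolated)
Conditions: SmI2 (2.5 equiv), t-BuOH (2 equiv), THF (0.01 M), −78 °C; aq. NH4Cl
Reagents that add atoms: none
Why: SmI2 (divalent samarium) reduces the chelated β-keto ester ketone to a ketyl, which adds to the terminal carbon of the vinyl ketone, and a second electron gives samarium enolate 19, protonated by tert-butanol (closest known type: chelation-controlled SmI2 ketyl–olefin cyclisation of unsaturated β-keto esters). The cyclohexane closes in the 6-endo-trig mode, preferred over 5-exo because the nucleophilic ketyl attacks the unsubstituted β-carbon of the enone and leaves an α-keto radical instead of a primary one. The new C2 stereocentre is controlled by a chair-like transition state in which the chain on C1 and the silyloxypropyl group on C8 are equatorial, the ester is axial and trivalent samarium bridges the ketyl oxygen and the ester carbonyl, so the oxygen ends equatorial and cis to the ester and the methyl axial. The step needs reduction of the acetyl group in preference to the enone, which the chelate should secure at −78 °C without HMPA, and it should leave the diene, the ring alkene and the C8 centre alone because the enolate forms on the far side (C4) and no free base is present.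

Step 12
Reactants: 20 hydroxy keto ester
Product: 22 (1R,2S,5R,8S)-2-hydroxy-2-methyl-5-(prop-1-en-2-yl)-8-[3-(TBSO)propyl]-1-Ch-6-oxabicyclo[3.2.1]octan-7-one, via adduct 21 (not isolated)
Conditions: CH2=C(CH3)MgBr (3 equiv), CeCl3 (3 equiv), THF, −78 → 0 °C; aq. NH4Cl
Reagents that add atoms: isopropenylmagnesium bromide CC(=C)[Mg]Br
Why: Organocerium 1,2-addition suppresses enolisation of the hindered ketone; the axial ester blocks the axial trajectory, so the nucleophile should enter equatorially and the axial alkoxide, 1,3-diaxial to the ester, lactonises (this carbinol configuration is erased in step 15, so the other epimer would converge).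

Step 13
Reactants: 22 bridged lactone
Product: 23 (1R,2S,3S,4S)-3-(hydroxymethyl)-4-methyl-1-(prop-1-en-2-yl)-2-[3-(TBSO)propyl]-3-Ch-cyclohexane-1,4-diol
Conditions: LiAlH4, THF, 0 °C → rt; aq. Rochelle salt
Reagents that add atoms: none
Why: Hydride reduction of the lactone gives the primary alcohol (future C7–OH) and frees the tertiary allylic alcohol; silyl ether and alkenes are inert.

Step 14
Reactants: 23 triol
Product: 24 (1R,2S,3S,4S)-3-[(TBSO)methyl]-4-methyl-1-(prop-1-en-2-yl)-2-[3-(TBSO)propyl]-3-Ch-cyclohexane-1,4-diol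
Conditions: TBSCl (1.1 equiv), imidazole, CH2Cl2, 0 °C → rt
Reagents that add atoms: tert-butyldimethylsilyl chloride CC(C)(C)[Si](C)(C)Cl
Why: Silylation should be selective for the single primary hydroxyl over the two tertiary ones.

Step 15
Reactants: 24 bis-silyl ether
Product: 25 2-[(2R,3S,4S)-3-[(TBSO)methyl]-4-hydroxy-4-methyl-2-[3-(TBSO)propyl]-3-Ch-cyclohexylidene]propanal (E/Z mixture)
Conditions: (C5H5NH)[CrO3Cl] (pyridinium chlorochromate, 3 equiv), NaOAc, 4 Å molecular sieves, CH2Cl2, rt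
Reagents that add atoms: none
Why: Babler–Dauben oxidative 1,3-transposition: the tertiary allylic chromate ester undergoes a [3,3] shift and the primary allylic chromate is oxidised to the tetrasubstituted enal, while the non-allylic tertiary alcohol is inert.

Step 16
Reactants: 25 enal
Product: 27 (2S)-2-[(1S,2S,5R,8S)-2-hydroxy-8-(3-hydroxypropyl)-2-methyl-1-Ch-6-oxabicyclo[3.2.1]octan-5-yl]propanal (CNP0419303.1), via diol enal 26 (not isolated)
Conditions: HF·pyridine, pyridine, THF, 0 °C → rt; then DBU (0.3 equiv), CH2Cl2, rt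
Reagents that add atoms: none
Why: Desilylation followed by base-mediated intramolecular oxa-Michael addition (5-exo-trig): the hydroxymethyl oxygen on C1 can reach C5 only from its own face, which fixes C5, and DBU equilibrates the α-formyl centre to the epimer expected to be more stable (methyl gauche to the ring oxygen, formyl away from it); iridals keep a free 3-hydroxypropyl group beside the same enal, so the six-membered alternative is not expected, and the tertiary C2–OH would give a more strained 7-oxabicyclo[2.2.1]heptane.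

## Compound list

1 | (+)-cis-α-irone, (3E)-4-[(1R,5S)-2,5,6,6-tetramethylcyclohex-2-en-1-yl]but-3-en-2-one | CC1=CC[C@H](C)C(C)(C)[C@@H]1/C=C/C(C)=O | starting material
2 | diethyl (3E)-4-[(1R,5S)-2,5,6,6-tetramethylcyclohex-2-en-1-yl]buta-1,3-dien-2-yl phosphate | CC1=CC[C@H](C)C(C)(C)[C@@H]1/C=C/C(=C)OP(=O)(OCC)OCC | intermediate
3 | (3E)-4-[(1R,5S)-2,5,6,6-tetramethylcyclohex-2-en-1-yl]but-3-en-1-yne | CC1=CC[C@H](C)C(C)(C)[C@@H]1/C=C/C#C | intermediate
4 | dimethyl{(1E,3E)-2-methyl-4-[(1R,5S)-2,5,6,6-tetramethylcyclohex-2-en-1-yl]buta-1,3-dien-1-yl}alane | CC1=CC[C@H](C)C(C)(C)[C@@H]1/C=C/C(C)=C/[Al](C)C | intermediate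
5 | Ch–OH, (3E,5E)-4-methyl-6-[(1R,5S)-2,5,6,6-tetramethylcyclohex-2-en-1-yl]hexa-3,5-dien-1-ol | CC1=CC[C@H](C)C(C)(C)[C@@H]1/C=C/C(C)=C/CCO | intermediate
6 | Ch–I, (1R,5S)-1-[(1E,3E)-6-iodo-3-methylhexa-1,3-dien-1-yl]-2,5,6,6-tetramethylcyclohex-2-ene | CC1=CC[C@H](C)C(C)(C)[C@@H]1/C=C/C(C)=C/CCI | intermediate
7 | 4-(tert-butyldimethylsilyloxy)butanal | O=CCCCO[Si](C)(C)C(C)(C)C | starting material
8 | nitromethane | C[N+](=O)[O-] | starting material
9 | 5-(tert-butyldimethylsilyloxy)-1-nitropentan-2-ol | O=[N+]([O-])CC(O)CCCO[Si](C)(C)C(C)(C)C | intermediate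
10 | tert-butyldimethyl{[(4E)-5-nitropent-4-en-1-yl]oxy}silane | O=[N+]([O-])/C=C/CCCO[Si](C)(C)C(C)(C)C | intermediate
11 | dimethyl malonate | COC(=O)CC(=O)OC | starting material
12 | dimethyl 2-[(2S)-5-(TBSO)-1-nitropentan-2-yl]propanedioate | O=[N+]([O-])C[C@H](C(C(=O)OC)C(=O)OC)CCCO[Si](C)(C)C(C)(C)C | intermediate
13 | dimethyl 2-[(2S)-5-(TBSO)-1-oxopentan-2-yl]propanedioate | O=C[C@H](C(C(=O)OC)C(=O)OC)CCCO[Si](C)(C)C(C)(C)C | intermediate
14 | dimethyl 2-[(4S)-7-(TBSO)-3-hydroxyhept-1-en-4-yl]propanedioate (carbinol epimers) | C=CC(O)[C@H](C(C(=O)OC)C(=O)OC)CCCO[Si](C)(C)C(C)(C)C | intermediate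
15 | methyl (4S)-4-[3-(TBSO)propyl]-5-ethenyl-2-oxooxolane-3-carboxylate (C3 and C5 epimers) | C=CC1OC(=O)C(C(=O)OC)[C@@H]1CCCO[Si](C)(C)C(C)(C)C | intermediate
16 | methyl (3S,4S)-4-[3-(TBSO)propyl]-3-Ch-5-ethenyl-2-oxooxolane-3-carboxylate (C5 epimers) | CC1=CC[C@H](C)C(C)(C)[C@@H]1/C=C/C(C)=C/CC[C@]2(C(=O)OC)C(=O)OC(C=C)[C@H]2CCCO[Si](C)(C)C(C)(C)C | intermediate
17 | methyl (2R,3S)-2-acetyl-2-Ch-3-(1-hydroxyprop-2-en-1-yl)-6-(TBSO)hexanoate (carbinol epimers) | CC1=CC[C@H](C)C(C)(C)[C@@H]1/C=C/C(C)=C/CC[C@](C(=O)OC)(C(C)=O)[C@@H](C(O)C=C)CCCO[Si](C)(C)C(C)(C)C | intermediate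
18 | methyl (2R,3S)-2-acetyl-2-Ch-3-(prop-2-enoyl)-6-(TBSO)hexanoate | CC1=CC[C@H](C)C(C)(C)[C@@H]1/C=C/C(C)=C/CC[C@](C(=O)OC)(C(C)=O)[C@@H](C(=O)C=C)CCCO[Si](C)(C)C(C)(C)C | intermediate
19 | bis(diiodosamarium) enolate–alkoxide of 20 | CC1=CC[C@H](C)C(C)(C)[C@@H]1/C=C/C(C)=C/CC[C@]2(C(=O)OC)[C@@](C)(O[Sm](I)I)CC=C(O[Sm](I)I)[C@H]2CCCO[Si](C)(C)C(C)(C)C | intermediate
20 | methyl (1R,2S,6S)-2-hydroxy-2-methyl-5-oxo-6-[3-(TBSO)propyl]-1-Ch-cyclohexane-1-carboxylate | CC1=CC[C@H](C)C(C)(C)[C@@H]1/C=C/C(C)=C/CC[C@]2(C(=O)OC)[C@@](C)(O)CCC(=O)[C@H]2CCCO[Si](C)(C)C(C)(C)C | intermediate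
21 | methyl (1R,2S,5R,6S)-2,5-dihydroxy-2-methyl-5-(prop-1-en-2-yl)-6-[3-(TBSO)propyl]-1-Ch-cyclohexane-1-carboxylate | CC1=CC[C@H](C)C(C)(C)[C@@H]1/C=C/C(C)=C/CC[C@]2(C(=O)OC)[C@@](C)(O)CC[C@](O)(C(C)=C)[C@H]2CCCO[Si](C)(C)C(C)(C)C | intermediate
22 | (1R,2S,5R,8S)-2-hydroxy-2-methyl-5-(prop-1-en-2-yl)-8-[3-(TBSO)propyl]-1-Ch-6-oxabicyclo[3.2.1]octan-7-one | CC1=CC[C@H](C)C(C)(C)[C@@H]1/C=C/C(C)=C/CC[C@]12C(=O)O[C@](C(C)=C)(CC[C@]1(C)O)[C@H]2CCCO[Si](C)(C)C(C)(C)C | intermediate
23 | (1R,2S,3S,4S)-3-(hydroxymethyl)-4-methyl-1-(prop-1-en-2-yl)-2-[3-(TBSO)propyl]-3-Ch-cyclohexane-1,4-diol | CC1=CC[C@H](C)C(C)(C)[C@@H]1/C=C/C(C)=C/CC[C@]2(CO)[C@@](C)(O)CC[C@](O)(C(C)=C)[C@H]2CCCO[Si](C)(C)C(C)(C)C | intermediate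
24 | (1R,2S,3S,4S)-3-[(TBSO)methyl]-4-methyl-1-(prop-1-en-2-yl)-2-[3-(TBSO)propyl]-3-Ch-cyclohexane-1,4-diol | CC1=CC[C@H](C)C(C)(C)[C@@H]1/C=C/C(C)=C/CC[C@]2(CO[Si](C)(C)C(C)(C)C)[C@@](C)(O)CC[C@](O)(C(C)=C)[C@H]2CCCO[Si](C)(C)C(C)(C)C | intermediate
25 | 2-[(2R,3S,4S)-3-[(TBSO)methyl]-4-hydroxy-4-methyl-2-[3-(TBSO)propyl]-3-Ch-cyclohexylidene]propanal | CC1=CC[C@H](C)C(C)(C)[C@@H]1/C=C/C(C)=C/CC[C@]2(CO[Si](C)(C)C(C)(C)C)[C@@](C)(O)CCC(=C(C)C=O)[C@H]2CCCO[Si](C)(C)C(C)(C)C | intermediate
26 | 2-[(2R,3S,4S)-4-hydroxy-3-(hydroxymethyl)-2-(3-hydroxypropyl)-4-methyl-3-Ch-cyclohexylidene]propanal | CC1=CC[C@H](C)C(C)(C)[C@@H]1/C=C/C(C)=C/CC[C@]2(CO)[C@@](C)(O)CCC(=C(C)C=O)[C@H]2CCCO | intermediate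
27 | (2S)-2-[(1S,2S,5R,8S)-2-hydroxy-8-(3-hydroxypropyl)-2-methyl-1-Ch-6-oxabicyclo[3.2.1]octan-5-yl]propanal, CNP0419303.1 | CC1=CC[C@H](C)C(C)(C)[C@@H]1/C=C/C(C)=C/CC[C@]12CO[C@]([C@H](C)C=O)(CC[C@]1(C)O)[C@H]2CCCO | target

## Summary

Total step count: 16. Longest linear sequence: 13 steps (steps 4–16, from aldehyde 7); the irone branch (steps 1–3) joins at step 8.

Steps most likely to fail:

1. Step 11 (key step). The vinyl ketone may be reduced on its own (conjugate reduction or coupling through its β-carbon) before the ketyl adds, or a samarium enolate may close a five-membered ring through the α-carbon. The fallback makes the same bond by a Barbier-type closure; it sets out from 16 and comes back at 20. Hydroboration of the vinyl group of 16 (9-BBN, THF; NaBO3) should give the hydroxyethyl lactone F1, and I2/PPh3/imidazole the iodoethyl lactone F2. MeLi at −78 °C opens the lactone to the iodo hydroxy ketone F3 (largely as its lactol). SmI2 with HMPA in THF then effects the known intramolecular Barbier cyclisation of an iodoalkyl β-keto ester within the same samarium chelate, giving the cyclohexanediol F4. Dess–Martin oxidation of its secondary alcohol returns 20.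

2. Step 15. The hindered tertiary allylic chromate may ionise and eliminate to dienes, or the [3,3] shift may be slower than oxidation of the polyene. The fallback sets out from 24 and comes back at 25: Ph3SiOReO3-catalysed 1,3-transposition (Et2O, 0 °C) should give the primary allylic alcohol F5, which MnO2 (allylic-selective) oxidises to 25.

3. Step 16. The freed 3-hydroxypropyl oxygen may compete in the conjugate addition (six-membered ether), or equilibration at the α-formyl centre may favour the wrong epimer. The fallback sets out from 23 and comes back at 27. Acetylation of the primary hydroxyl (Ac2O, pyridine) gives the acetate F6, and the pyridinium chlorochromate transposition the enal acetate F7. K2CO3 in MeOH liberates the hydroxy enal F8, which cyclises in the same medium to the silyl-protected bicyclic aldehyde F9 while the hydroxypropyl oxygen is still masked; the α-formyl epimers can be separated or re-equilibrated at this stage. HF·pyridine then gives 27.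

Further compounds
F1 | step 11 | methyl (3S,4S)-4-[3-(TBSO)propyl]-3-Ch-5-(2-hydroxyethyl)-2-oxooxolane-3-carboxylate | CC1=CC[C@H](C)C(C)(C)[C@@H]1/C=C/C(C)=C/CC[C@]2(C(=O)OC)C(=O)OC(CCO)[C@H]2CCCO[Si](C)(C)C(C)(C)C
F2 | step 11 | methyl (3S,4S)-4-[3-(TBSO)propyl]-3-Ch-5-(2-iodoethyl)-2-oxooxolane-3-carboxylate | CC1=CC[C@H](C)C(C)(C)[C@@H]1/C=C/C(C)=C/CC[C@]2(C(=O)OC)C(=O)OC(CCI)[C@H]2CCCO[Si](C)(C)C(C)(C)C
F3 | step 11 | methyl (2R,3S)-2-acetyl-2-Ch-3-(1-hydroxy-3-iodopropyl)-6-(TBSO)hexanoate | CC1=CC[C@H](C)C(C)(C)[C@@H]1/C=C/C(C)=C/CC[C@](C(=O)OC)(C(C)=O)[C@@H](C(O)CCI)CCCO[Si](C)(C)C(C)(C)C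
F4 | step 11 | methyl (1R,2S,6S)-2,5-dihydroxy-2-methyl-6-[3-(TBSO)propyl]-1-Ch-cyclohexane-1-carboxylate | CC1=CC[C@H](C)C(C)(C)[C@@H]1/C=C/C(C)=C/CC[C@]2(C(=O)OC)[C@@](C)(O)CCC(O)[C@H]2CCCO[Si](C)(C)C(C)(C)C
F5 | step 15 | 2-[(2R,3S,4S)-3-[(TBSO)methyl]-4-hydroxy-4-methyl-2-[3-(TBSO)propyl]-3-Ch-cyclohexylidene]propan-1-ol | CC1=CC[C@H](C)C(C)(C)[C@@H]1/C=C/C(C)=C/CC[C@]2(CO[Si](C)(C)C(C)(C)C)[C@@](C)(O)CCC(=C(C)CO)[C@H]2CCCO[Si](C)(C)C(C)(C)C
F6 | step 16 | primary acetate of 23 | CC1=CC[C@H](C)C(C)(C)[C@@H]1/C=C/C(C)=C/CC[C@]2(COC(C)=O)[C@@](C)(O)CC[C@](O)(C(C)=C)[C@H]2CCCO[Si](C)(C)C(C)(C)C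
F7 | step 16 | enal acetate, the acetoxymethyl analogue of 25 | CC1=CC[C@H](C)C(C)(C)[C@@H]1/C=C/C(C)=C/CC[C@]2(COC(C)=O)[C@@](C)(O)CCC(=C(C)C=O)[C@H]2CCCO[Si](C)(C)C(C)(C)C
F8 | step 16 | hydroxy enal, the mono-TBS (hydroxypropyl) ether of 26 | CC1=CC[C@H](C)C(C)(C)[C@@H]1/C=C/C(C)=C/CC[C@]2(CO)[C@@](C)(O)CCC(=C(C)C=O)[C@H]2CCCO[Si](C)(C)C(C)(C)C
F9 | step 16 | TBS ether of 27 at the hydroxypropyl oxygen | CC1=CC[C@H](C)C(C)(C)[C@@H]1/C=C/C(C)=C/CC[C@]12CO[C@]([C@H](C)C=O)(CC[C@]1(C)O)[C@H]2CCCO[Si](C)(C)C(C)(C)C
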